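Take the closed, stirred, isothermal vessel: substrate in solution, solid reagent given per volume, none of it dissolved at the start.

all flasks: substrate 18 mM
- summer: solid reagent 47 mM; run made earlier
- winter: solid reagent 42 mM; run made earlier
- green: solid reagent 54.0 mM; time 2.0 h
- amber: solid reagent 45.0 mM; time 2.0 h

- summer (time / min: substrate / %, adduct / %, product / %): 12.0: 77.2, 1.3, 1.0; 25.0: 58.5, 0.3, 0; 40.0: 39.8, 0, 0; 50.0: 33.6, 1.7, 0; 60.0: 27.4, 0, 0
- winter (time / min: substrate / %, adduct / %, product / %): 12.0: 76.4, 0.3, 0; 25.0: 57.5, 0.6, 0.5; 40.0: 42.7, 2.5, 1.2; 50.0: 36.2, 0, 0.3; 60.0: 28.0, 0.3, 0

(readings scatter by 1 percentage point)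

- given per volume of solution although it is solid: solid reagent
- at the start none of the solid reagent is in solution
- a reading of substrate is of its free form alone

* which of these there is most of at the end, counted by the substrate in it, green (adduct / product / substrate)
* which of these there is most of at the end, counted by the substrate in it, amber (adduct / product / substrate)
* the largest of these amounts at the end, in percent of the substrate charged, green
* the largest of these amounts at the end, in percent of the substrate charged, amber

Compare the charges first: substrate is the smaller even in the winter run, so write its balance. Subtract free substrate, adduct and product from the charge at the last summer reading, and 72.6% is gone. Call this the missing share, the part of the charge that shows in none of the three. The winter run, with less solid, gives 71.7%, and that difference lies within a scatter of 1 percentage point, so take the mean, 72.2%. Amber's charge of solid lies between those of the two runs, but green's lies beyond them, so treating green alike is an extrapolation. Now let each 60.0 min take the same fraction of what is left: the missing share at 2.0 h becomes 92.2%, which leaves about 7.80% as substrate. Adduct's highest reading is 2.5%, less than that substrate figure, so commit to substrate in both flasks.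

The forecast names substrate in green at 7.5% and substrate in amber at 7.5%, a little less than the 7.80% reckoned here, holding that “the substrate goes to something unseen”.

The flasks give substrate at 11.0% in green and substrate at 11.0% in amber.

    substrate + partner ⇌ adduct (K = 4.93 /M, k = 0.0182 /M/s)
    adduct → product (k = 6.65 × 10⁻⁵ /s)
    substrate ⇌ dormant form (K = 17.0, k = 3.74 × 10⁻⁴ /s)
    solid reagent ⇌ partner, rate k4*(cs4 - [partner]) while solid is left; crystals form when [partner] > cs4 (solubility = 4.90 mM, k = 2.90 × 10⁻⁴ /s)
    partner → decomposed reagent (k = 6.20 × 10⁻⁵ /s)

Green's missing share at 2.0 h is 88.6%, against 92.2% reckoned, and it stands as dormant form, 88.6%. In green, substrate passed into dormant form with half of that step's turnover up to 2.0 h done by 0.446 h, and later, at 1.00 h, adduct stood at 0.406% and product at 0.0834%. For green read at 80 min, the same fraction gives a missing share of 81.9%. That flask shows 80.0%, with substrate at 19.6%.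

(Readings and results were computed with constants of no real substance.)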